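**Retrosynthetic overview**
- The two acetates and the free C8 phenol are set at the end from a triol; the isopropylidene terminus comes from a B-alkyl Suzuki coupling on a C12 vinyl group.
- The carbocyclic ring B is closed late by an intramolecular Heck reaction (C1–C8a) on a C8a aryl triflate; the C1 methyl comes from hydroxyl-directed hydrogenation of the exocyclic methylene, and C2 from asymmetric transfer hydrogenation of an ynone.
- C2 is attached to C3 by Arndt–Eistert homologation after converting CH2NO2 into CO2H.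
- Key bond C4–C11: organocatalytic Michael addition of propanal (fragment 2) to an aryl nitroalkene (fragment 1), which sets C4 and C11 together.
- Aromatic ring A is taken intact from methyl vanillate (Duff formylation, Henry condensation); ring order: ring A (starting material), a transient lactol ring, then ring B by the Heck closure.

Assumption: atoms are labelled C1 (CH–CH3), C2 (CH–O), C3, C4 (CH–side chain), C4a–C8a and C11 (side-chain CH), so the target SMILES reads (1S,2S,4S,11S); all named reagents are taken as commercial.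

**Step 1**
Reactants: 1 methyl 4-hydroxy-3-methoxybenzoate (methyl vanillate)
Product: 2 methyl 3-formyl-4-hydroxy-5-methoxybenzoate
Conditions: hexamethylenetetramine (2 equiv), CF3CO2H, 90 °C, 12 h; then H2O, 60 °C
Reagents that add atoms: hexamethylenetetramine (C1N2CN3CN1CN(C2)C3); water (O)
Why: Duff formylation attacks the only free position ortho to the phenol, and hydrolysis of the benzyliminium gives the salicylaldehyde with the ester para and the methoxy group ortho to the OH.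

**Step 2**
Reactants: 2 methyl 3-formyl-4-hydroxy-5-methoxybenzoate
Product: 3 methyl 4-hydroxy-3-methoxy-5-[(E)-2-nitroethenyl]benzoate
Conditions: CH3NO2 (10 equiv), NH4OAc (1 equiv), AcOH, 100 °C
Reagents that add atoms: nitromethane (C[N+](=O)[O-])
Why: Henry (nitroaldol) condensation with dehydration in situ gives the thermodynamically favoured E-nitroalkene.

**Step 3**
Reactants: 3 methyl 4-hydroxy-3-methoxy-5-[(E)-2-nitroethenyl]benzoate; 4 propanal
Product: 6 methyl 4-hydroxy-3-[(2S,3R)-4-hydroxy-3-methyl-1-nitrobutan-2-yl]-5-methoxybenzoate, via lactol 5 (not isolated)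
Conditions: (S)-α,α-diphenylprolinol trimethylsilyl ether (10 mol%), propanal (3 equiv), CH2Cl2, 0 °C to rt; then MeOH, NaBH4, 0 °C
Reagents that add atoms: none
Why: Enamine-catalysed asymmetric Michael addition (Hayashi–Jørgensen type): the E-enamine of propanal, shielded on one face by the catalyst, adds to the nitroalkene to give the syn (2R,3S) adduct, which sets C4 (S) and C11 in one step; the adduct is trapped as the lactol and reduced at once so the α-stereocentre cannot epimerise.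

**Step 4**
Reactants: 6 methyl 4-hydroxy-3-[(2S,3R)-4-hydroxy-3-methyl-1-nitrobutan-2-yl]-5-methoxybenzoate
Product: 7 methyl 3-[(2S,3R)-4-hydroxy-3-methyl-1-nitrobutan-2-yl]-5-methoxy-4-(trifluoromethylsulfonyloxy)benzoate
Conditions: PhNTf2 (1.1 equiv), Et3N (1.5 equiv), DMAP (10 mol%), CH2Cl2, 0 °C to rt
Reagents that add atoms: N-phenylbis(trifluoromethanesulfonimide) (O=S(=O)(N(c1ccccc1)S(=O)(=O)C(F)(F)F)C(F)(F)F)
Why: Chemoselective O-sulfonylation: only the acidic phenol is converted by the mild triflating agent, and the triflate serves both as a non-nucleophilic protecting group and as the later Heck handle.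

**Step 5**
Reactants: 7 methyl 3-[(2S,3R)-4-hydroxy-3-methyl-1-nitrobutan-2-yl]-5-methoxy-4-(trifluoromethylsulfonyloxy)benzoate
Product: 8 methyl 3-[(2S,3R)-4-(tert-butyldimethylsilyloxy)-3-methyl-1-nitrobutan-2-yl]-5-methoxy-4-(trifluoromethylsulfonyloxy)benzoate
Conditions: TBSCl (1.2 equiv), imidazole (2.5 equiv), DMF, rt
Reagents that add atoms: tert-butyldimethylsilyl chloride (CC(C)(C)[Si](C)(C)Cl)
Why: Standard silylation of the primary alcohol masks C12 until the ring has been built.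

**Step 6**
Reactants: 8 methyl 3-[(2S,3R)-4-(tert-butyldimethylsilyloxy)-3-methyl-1-nitrobutan-2-yl]-5-methoxy-4-(trifluoromethylsulfonyloxy)benzoate
Product: 9 (2S,3R)-4-(tert-butyldimethylsilyloxy)-2-[3-methoxy-5-(methoxycarbonyl)-2-(trifluoromethylsulfonyloxy)phenyl]-3-methylbutanoic acid
Conditions: NaNO2 (3 equiv), AcOH (10 equiv), DMSO, 35 °C
Reagents that add atoms: sodium nitrite ([Na+].[O-]N=O)
Why: Nitrosative Nef-type conversion of a primary nitroalkane into the carboxylic acid (through the nitrolic acid and nitrile oxide) runs under weakly acidic conditions that do not enolise the benzylic C4 centre.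

**Step 7**
Reactants: 9 (2S,3R)-4-(tert-butyldimethylsilyloxy)-2-[3-methoxy-5-(methoxycarbonyl)-2-(trifluoromethylsulfonyloxy)phenyl]-3-methylbutanoic acid
Product: 11 methyl 3-[(3S,4R)-5-(tert-butyldimethylsilyloxy)-1-diazo-4-methyl-2-oxopentan-3-yl]-5-methoxy-4-(trifluoromethylsulfonyloxy)benzoate, via acid chloride 10 (not isolated)
Conditions: 1-chloro-N,N,2-trimethylprop-1-en-1-amine (1.3 equiv), CH2Cl2, 0 °C to rt; then CH2N2 (3 equiv), Et2O, 0 °C
Reagents that add atoms: diazomethane (C=[N+]=[N-])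
Why: First half of the Arndt–Eistert homologation: the acid chloride is made under neutral conditions and acylates diazomethane without any amine base, so no ketene forms and C4 keeps its configuration.

**Step 8**
Reactants: 11 methyl 3-[(3S,4R)-5-(tert-butyldimethylsilyloxy)-1-diazo-4-methyl-2-oxopentan-3-yl]-5-methoxy-4-(trifluoromethylsulfonyloxy)benzoate
Product: 13 methyl 3-[(2R,3S)-1-(tert-butyldimethylsilyloxy)-5-[methoxy(methyl)amino]-2-methyl-5-oxopentan-3-yl]-5-methoxy-4-(trifluoromethylsulfonyloxy)benzoate, via ketene 12 (not isolated)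
Conditions: hν (365 nm), MeNHOMe (3 equiv), THF, 0 °C to rt
Reagents that add atoms: N,O-dimethylhydroxylamine (CNOC)
Why: Photochemical Wolff rearrangement: the benzylic carbon migrates with retention, and the ketene is trapped by the amine to give the Weinreb amide with C3 as CH2 and C2 as the carbonyl.

**Step 9**
Reactants: 13 methyl 3-[(2R,3S)-1-(tert-butyldimethylsilyloxy)-5-[methoxy(methyl)amino]-2-methyl-5-oxopentan-3-yl]-5-methoxy-4-(trifluoromethylsulfonyloxy)benzoate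
Product: 14 methyl 3-[(2R,3S)-1-(tert-butyldimethylsilyloxy)-2-methyl-5-oxo-7-(trimethylsilyl)hept-6-yn-3-yl]-5-methoxy-4-(trifluoromethylsulfonyloxy)benzoate
Conditions: (trimethylsilyl)acetylene (2.5 equiv), n-BuLi (2.3 equiv), THF, −78 °C; then 13, −78 to −30 °C; aq. NH4Cl
Reagents that add atoms: (trimethylsilyl)acetylene (C#C[Si](C)(C)C)
Why: Weinreb ketone synthesis: the chelated tetrahedral adduct stops at the ketone stage, and a lithium acetylide at low temperature leaves the aryl ester and the aryl triflate alone.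

**Step 10**
Reactants: 14 methyl 3-[(2R,3S)-1-(tert-butyldimethylsilyloxy)-2-methyl-5-oxo-7-(trimethylsilyl)hept-6-yn-3-yl]-5-methoxy-4-(trifluoromethylsulfonyloxy)benzoate
Product: 15 methyl 3-[(2R,3S,5S)-1-(tert-butyldimethylsilyloxy)-5-hydroxy-2-methyl-7-(trimethylsilyl)hept-6-yn-3-yl]-5-methoxy-4-(trifluoromethylsulfonyloxy)benzoate
Conditions: Ru[(S,S)-TsDPEN](p-cymene) (preformed amido complex, 2 mol%), i-PrOH, 25 °C
Reagents that add atoms: none
Why: Noyori asymmetric transfer hydrogenation of an alkynyl ketone: the (S,S) catalyst places the alkyne as the π-substituent and delivers hydride to give the (S)-propargylic alcohol, so C2 is set by reagent control.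

**Step 11**
Reactants: 15 methyl 3-[(2R,3S,5S)-1-(tert-butyldimethylsilyloxy)-5-hydroxy-2-methyl-7-(trimethylsilyl)hept-6-yn-3-yl]-5-methoxy-4-(trifluoromethylsulfonyloxy)benzoate
Product: 16 methyl 3-[(2R,3S,5S)-1-(tert-butyldimethylsilyloxy)-5-hydroxy-2-methylhept-6-yn-3-yl]-5-methoxy-4-(trifluoromethylsulfonyloxy)benzoate
Conditions: AgNO3 (10 mol%), MeOH/H2O/CH2Cl2 7:1:4, rt
Reagents that add atoms: none
Why: Silver-catalysed protodesilylation removes only the alkynyl silane and avoids the alkoxide bases that would cleave the aryl triflate.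

**Step 12**
Reactants: 16 methyl 3-[(2R,3S,5S)-1-(tert-butyldimethylsilyloxy)-5-hydroxy-2-methylhept-6-yn-3-yl]-5-methoxy-4-(trifluoromethylsulfonyloxy)benzoate
Product: 17 methyl 3-[(2R,3S,5S)-1-(tert-butyldimethylsilyloxy)-5-hydroxy-2-methylhept-6-en-3-yl]-5-methoxy-4-(trifluoromethylsulfonyloxy)benzoate
Conditions: H2 (1 atm), Pd/CaCO3 poisoned with Pb(OAc)2, quinoline, EtOAc, rt
Reagents that add atoms: none
Why: Lindlar semihydrogenation stops at the terminal alkene and leaves the triflate and the carbinol centre unchanged.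

**Step 13**
Reactants: 17 methyl 3-[(2R,3S,5S)-1-(tert-butyldimethylsilyloxy)-5-hydroxy-2-methylhept-6-en-3-yl]-5-methoxy-4-(trifluoromethylsulfonyloxy)benzoate
Product: 18 methyl (6S,8S)-8-[(2R)-1-(tert-butyldimethylsilyloxy)propan-2-yl]-6-hydroxy-4-methoxy-5-methylidene-5,6,7,8-tetrahydronaphthalene-2-carboxylate
Conditions: Pd(OAc)2 (10 mol%), PPh3 (30 mol%), Et3N (3 equiv), MeCN, 80 °C
Reagents that add atoms: none
Why: Intramolecular 6-exo-trig Heck reaction forms the C1–C8a bond, and because the only β-hydrogen of the alkylpalladium sits on C1, elimination gives the exocyclic methylene next to the intact C2 carbinol.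

**Step 14**
Reactants: 18 methyl (6S,8S)-8-[(2R)-1-(tert-butyldimethylsilyloxy)propan-2-yl]-6-hydroxy-4-methoxy-5-methylidene-5,6,7,8-tetrahydronaphthalene-2-carboxylate
Product: 19 methyl (5S,6S,8S)-8-[(2R)-1-(tert-butyldimethylsilyloxy)propan-2-yl]-6-hydroxy-4-methoxy-5-methyl-5,6,7,8-tetrahydronaphthalene-2-carboxylate
Conditions: [Ir(cod)(PCy3)(py)]PF6 (5 mol%), H2 (1 atm), CH2Cl2, 0 °C to rt
Reagents that add atoms: none
Why: Hydroxyl-directed homogeneous hydrogenation: iridium bound to the C2–OH delivers both hydrogens to the same face, so the new C1 methyl ends up trans to the oxygen (C1 S).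

**Step 15**
Reactants: 19 methyl (5S,6S,8S)-8-[(2R)-1-(tert-butyldimethylsilyloxy)propan-2-yl]-6-hydroxy-4-methoxy-5-methyl-5,6,7,8-tetrahydronaphthalene-2-carboxylate
Product: 20 methyl (5S,6S,8S)-6-acetoxy-8-[(2R)-1-(tert-butyldimethylsilyloxy)propan-2-yl]-4-methoxy-5-methyl-5,6,7,8-tetrahydronaphthalene-2-carboxylate
Conditions: Ac2O (2 equiv), pyridine, DMAP (cat.), CH2Cl2, rt
Reagents that add atoms: acetic anhydride (CC(=O)OC(C)=O)
Why: Acylation blocks the C2–OH, which would otherwise form a bridged lactol with the cis-disposed C12 aldehyde made two steps later.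

**Step 16**
Reactants: 20 methyl (5S,6S,8S)-6-acetoxy-8-[(2R)-1-(tert-butyldimethylsilyloxy)propan-2-yl]-4-methoxy-5-methyl-5,6,7,8-tetrahydronaphthalene-2-carboxylate
Product: 21 methyl (5S,6S,8S)-6-acetoxy-8-[(2R)-1-hydroxypropan-2-yl]-4-methoxy-5-methyl-5,6,7,8-tetrahydronaphthalene-2-carboxylate
Conditions: HF·pyridine, THF/pyridine, 0 °C to rt
Reagents that add atoms: none
Why: Fluoride-mediated desilylation under buffered acidic conditions leaves both esters untouched.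

**Step 17**
Reactants: 21 methyl (5S,6S,8S)-6-acetoxy-8-[(2R)-1-hydroxypropan-2-yl]-4-methoxy-5-methyl-5,6,7,8-tetrahydronaphthalene-2-carboxylate
Product: 22 methyl (5S,6S,8S)-6-acetoxy-4-methoxy-5-methyl-8-[(2R)-1-oxopropan-2-yl]-5,6,7,8-tetrahydronaphthalene-2-carboxylate
Conditions: Dess–Martin periodinane (1.3 equiv), CH2Cl2, 0 °C to rt
Reagents that add atoms: none
Why: Dess–Martin oxidation gives the α-branched aldehyde under neutral conditions without epimerising C11.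

**Step 18**
Reactants: 22 methyl (5S,6S,8S)-6-acetoxy-4-methoxy-5-methyl-8-[(2R)-1-oxopropan-2-yl]-5,6,7,8-tetrahydronaphthalene-2-carboxylate
Product: 23 methyl (5S,6S,8S)-6-acetoxy-8-[(2S)-but-3-en-2-yl]-4-methoxy-5-methyl-5,6,7,8-tetrahydronaphthalene-2-carboxylate
Conditions: Ph3PCH3Br (1.4 equiv), KN(SiMe3)2 (1.3 equiv), THF, 0 °C; then 22, −78 to 0 °C
Reagents that add atoms: methyltriphenylphosphonium bromide (C[P+](c1ccccc1)(c1ccccc1)c1ccccc1.[Br-])
Why: Wittig methylenation with a salt-free ylide at low temperature reacts with the aldehyde far faster than with the esters and does not epimerise the α-centre.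

**Step 19**
Reactants: 23 methyl (5S,6S,8S)-6-acetoxy-8-[(2S)-but-3-en-2-yl]-4-methoxy-5-methyl-5,6,7,8-tetrahydronaphthalene-2-carboxylate
Product: 25 methyl (5S,6S,8S)-6-acetoxy-4-methoxy-5-methyl-8-[(2S)-6-methylhept-5-en-2-yl]-5,6,7,8-tetrahydronaphthalene-2-carboxylate, via alkylborane 24 (not isolated)
Conditions: 9-BBN-H (1.5 equiv), THF, rt; then 1-bromo-2-methylprop-1-ene (2 equiv), Pd(dppf)Cl2 (5 mol%), AsPh3 (10 mol%), Cs2CO3 (3 equiv), DMF/H2O, rt
Reagents that add atoms: 1-bromo-2-methylprop-1-ene (CC(C)=CBr)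
Why: Anti-Markovnikov hydroboration of the terminal alkene followed by B-alkyl Suzuki–Miyaura coupling with the vinyl bromide installs the trisubstituted alkene regiospecifically, with no stereocentre involved.

**Step 20**
Reactants: 25 methyl (5S,6S,8S)-6-acetoxy-4-methoxy-5-methyl-8-[(2S)-6-methylhept-5-en-2-yl]-5,6,7,8-tetrahydronaphthalene-2-carboxylate
Product: 26 (1S,2S,4S)-6-(hydroxymethyl)-8-methoxy-1-methyl-4-[(2S)-6-methylhept-5-en-2-yl]-1,2,3,4-tetrahydronaphthalen-2-ol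
Conditions: LiAlH4 (3 equiv), THF, 0 °C
Reagents that add atoms: none
Why: Hydride reduction turns the aryl ester into the benzylic alcohol and removes the temporary acetate, while the isolated alkene is inert.

**Step 21**
Reactants: 26 (1S,2S,4S)-6-(hydroxymethyl)-8-methoxy-1-methyl-4-[(2S)-6-methylhept-5-en-2-yl]-1,2,3,4-tetrahydronaphthalen-2-ol
Product: 27 (1S,2S,4S)-6-(hydroxymethyl)-1-methyl-4-[(2S)-6-methylhept-5-en-2-yl]-1,2,3,4-tetrahydronaphthalene-2,8-diol
Conditions: NaSEt (6 equiv), DMF, 130 °C; aq. NH4Cl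
Reagents that add atoms: none
Why: SN2 demethylation of the aryl methyl ether by thiolate tolerates the alkene and both alcohols, and the benzylic alcohol is meta to the phenoxide so no quinone methide can form.

**Step 22**
Reactants: 27 (1S,2S,4S)-6-(hydroxymethyl)-1-methyl-4-[(2S)-6-methylhept-5-en-2-yl]-1,2,3,4-tetrahydronaphthalene-2,8-diol
Product: 28 [(5S,6S,8S)-4,6-diacetoxy-5-methyl-8-[(2S)-6-methylhept-5-en-2-yl]-5,6,7,8-tetrahydronaphthalen-2-yl]methyl acetate
Conditions: Ac2O (6 equiv), pyridine, DMAP (cat.), rt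
Reagents that add atoms: acetic anhydride (CC(=O)OC(C)=O)
Why: Exhaustive acetylation avoids any need to distinguish the alcohols from the phenol at this stage.

**Step 23**
Reactants: 28 [(5S,6S,8S)-4,6-diacetoxy-5-methyl-8-[(2S)-6-methylhept-5-en-2-yl]-5,6,7,8-tetrahydronaphthalen-2-yl]methyl acetate
Product: 29 [(5S,6S,8S)-6-acetoxy-4-hydroxy-5-methyl-8-[(2S)-6-methylhept-5-en-2-yl]-5,6,7,8-tetrahydronaphthalen-2-yl]methyl acetate (CNP0210401.1)
Conditions: NH4OAc (10 equiv), MeOH/H2O 4:1, rt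
Reagents that add atoms: none
Why: Chemoselective solvolysis of the aryl acetate: phenoxide is a far better leaving group than an alkoxide, so the two alkyl acetates remain.

**Compound list**
1 | methyl 4-hydroxy-3-methoxybenzoate (methyl vanillate) | COC(=O)c1ccc(O)c(OC)c1 | starting material
2 | methyl 3-formyl-4-hydroxy-5-methoxybenzoate | COC(=O)c1cc(OC)c(O)c(C=O)c1 | intermediate
3 | methyl 4-hydroxy-3-methoxy-5-[(E)-2-nitroethenyl]benzoate | COC(=O)c1cc(OC)c(O)c(/C=C/[N+](=O)[O-])c1 | intermediate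
4 | propanal | CCC=O | starting material
5 | methyl (3R,4S)-2-hydroxy-8-methoxy-3-methyl-4-(nitromethyl)-3,4-dihydro-2H-chromene-6-carboxylate (lactol, anomer mixture) | COC(=O)c1cc(OC)c2OC(O)[C@H](C)[C@H](C[N+](=O)[O-])c2c1 | intermediate
6 | methyl 4-hydroxy-3-[(2S,3R)-4-hydroxy-3-methyl-1-nitrobutan-2-yl]-5-methoxybenzoate | COC(=O)c1cc(OC)c(O)c(c1)[C@H]([C@@H](C)CO)C[N+](=O)[O-] | intermediate
7 | methyl 3-[(2S,3R)-4-hydroxy-3-methyl-1-nitrobutan-2-yl]-5-methoxy-4-(trifluoromethylsulfonyloxy)benzoate | COC(=O)c1cc(OC)c(OS(=O)(=O)C(F)(F)F)c(c1)[C@H]([C@@H](C)CO)C[N+](=O)[O-] | intermediate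
8 | methyl 3-[(2S,3R)-4-(tert-butyldimethylsilyloxy)-3-methyl-1-nitrobutan-2-yl]-5-methoxy-4-(trifluoromethylsulfonyloxy)benzoate | COC(=O)c1cc(OC)c(OS(=O)(=O)C(F)(F)F)c(c1)[C@H]([C@@H](C)CO[Si](C)(C)C(C)(C)C)C[N+](=O)[O-] | intermediate
9 | (2S,3R)-4-(tert-butyldimethylsilyloxy)-2-[3-methoxy-5-(methoxycarbonyl)-2-(trifluoromethylsulfonyloxy)phenyl]-3-methylbutanoic acid | COC(=O)c1cc(OC)c(OS(=O)(=O)C(F)(F)F)c(c1)[C@H]([C@@H](C)CO[Si](C)(C)C(C)(C)C)C(=O)O | intermediate
10 | (2S,3R)-4-(tert-butyldimethylsilyloxy)-2-[3-methoxy-5-(methoxycarbonyl)-2-(trifluoromethylsulfonyloxy)phenyl]-3-methylbutanoyl chloride | COC(=O)c1cc(OC)c(OS(=O)(=O)C(F)(F)F)c(c1)[C@H]([C@@H](C)CO[Si](C)(C)C(C)(C)C)C(=O)Cl | intermediate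
11 | methyl 3-[(3S,4R)-5-(tert-butyldimethylsilyloxy)-1-diazo-4-methyl-2-oxopentan-3-yl]-5-methoxy-4-(trifluoromethylsulfonyloxy)benzoate | COC(=O)c1cc(OC)c(OS(=O)(=O)C(F)(F)F)c(c1)[C@H]([C@@H](C)CO[Si](C)(C)C(C)(C)C)C(=O)C=[N+]=[N-] | intermediate
12 | methyl 3-[(2R,3R)-1-(tert-butyldimethylsilyloxy)-2-methyl-5-oxopent-4-en-3-yl]-5-methoxy-4-(trifluoromethylsulfonyloxy)benzoate (ketene) | COC(=O)c1cc(OC)c(OS(=O)(=O)C(F)(F)F)c(c1)[C@H]([C@@H](C)CO[Si](C)(C)C(C)(C)C)C=C=O | intermediate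
13 | methyl 3-[(2R,3S)-1-(tert-butyldimethylsilyloxy)-5-[methoxy(methyl)amino]-2-methyl-5-oxopentan-3-yl]-5-methoxy-4-(trifluoromethylsulfonyloxy)benzoate | COC(=O)c1cc(OC)c(OS(=O)(=O)C(F)(F)F)c(c1)[C@H]([C@@H](C)CO[Si](C)(C)C(C)(C)C)CC(=O)N(C)OC | intermediate
14 | methyl 3-[(2R,3S)-1-(tert-butyldimethylsilyloxy)-2-methyl-5-oxo-7-(trimethylsilyl)hept-6-yn-3-yl]-5-methoxy-4-(trifluoromethylsulfonyloxy)benzoate | COC(=O)c1cc(OC)c(OS(=O)(=O)C(F)(F)F)c(c1)[C@H]([C@@H](C)CO[Si](C)(C)C(C)(C)C)CC(=O)C#C[Si](C)(C)C | intermediate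
15 | methyl 3-[(2R,3S,5S)-1-(tert-butyldimethylsilyloxy)-5-hydroxy-2-methyl-7-(trimethylsilyl)hept-6-yn-3-yl]-5-methoxy-4-(trifluoromethylsulfonyloxy)benzoate | COC(=O)c1cc(OC)c(OS(=O)(=O)C(F)(F)F)c(c1)[C@H]([C@@H](C)CO[Si](C)(C)C(C)(C)C)C[C@H](O)C#C[Si](C)(C)C | intermediate
16 | methyl 3-[(2R,3S,5S)-1-(tert-butyldimethylsilyloxy)-5-hydroxy-2-methylhept-6-yn-3-yl]-5-methoxy-4-(trifluoromethylsulfonyloxy)benzoate | COC(=O)c1cc(OC)c(OS(=O)(=O)C(F)(F)F)c(c1)[C@H]([C@@H](C)CO[Si](C)(C)C(C)(C)C)C[C@H](O)C#C | intermediate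
17 | methyl 3-[(2R,3S,5S)-1-(tert-butyldimethylsilyloxy)-5-hydroxy-2-methylhept-6-en-3-yl]-5-methoxy-4-(trifluoromethylsulfonyloxy)benzoate | COC(=O)c1cc(OC)c(OS(=O)(=O)C(F)(F)F)c(c1)[C@H]([C@@H](C)CO[Si](C)(C)C(C)(C)C)C[C@H](O)C=C | intermediate
18 | methyl (6S,8S)-8-[(2R)-1-(tert-butyldimethylsilyloxy)propan-2-yl]-6-hydroxy-4-methoxy-5-methylidene-5,6,7,8-tetrahydronaphthalene-2-carboxylate | COC(=O)c1cc(OC)c2c(c1)[C@H]([C@@H](C)CO[Si](C)(C)C(C)(C)C)C[C@H](O)C2=C | intermediate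
19 | methyl (5S,6S,8S)-8-[(2R)-1-(tert-butyldimethylsilyloxy)propan-2-yl]-6-hydroxy-4-methoxy-5-methyl-5,6,7,8-tetrahydronaphthalene-2-carboxylate | COC(=O)c1cc(OC)c2c(c1)[C@H]([C@@H](C)CO[Si](C)(C)C(C)(C)C)C[C@H](O)[C@H]2C | intermediate
20 | methyl (5S,6S,8S)-6-acetoxy-8-[(2R)-1-(tert-butyldimethylsilyloxy)propan-2-yl]-4-methoxy-5-methyl-5,6,7,8-tetrahydronaphthalene-2-carboxylate | COC(=O)c1cc(OC)c2c(c1)[C@H]([C@@H](C)CO[Si](C)(C)C(C)(C)C)C[C@H](OC(C)=O)[C@H]2C | intermediate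
21 | methyl (5S,6S,8S)-6-acetoxy-8-[(2R)-1-hydroxypropan-2-yl]-4-methoxy-5-methyl-5,6,7,8-tetrahydronaphthalene-2-carboxylate | COC(=O)c1cc(OC)c2c(c1)[C@H]([C@@H](C)CO)C[C@H](OC(C)=O)[C@H]2C | intermediate
22 | methyl (5S,6S,8S)-6-acetoxy-4-methoxy-5-methyl-8-[(2R)-1-oxopropan-2-yl]-5,6,7,8-tetrahydronaphthalene-2-carboxylate | COC(=O)c1cc(OC)c2c(c1)[C@H]([C@@H](C)C=O)C[C@H](OC(C)=O)[C@H]2C | intermediate
23 | methyl (5S,6S,8S)-6-acetoxy-8-[(2S)-but-3-en-2-yl]-4-methoxy-5-methyl-5,6,7,8-tetrahydronaphthalene-2-carboxylate | COC(=O)c1cc(OC)c2c(c1)[C@H]([C@@H](C)C=C)C[C@H](OC(C)=O)[C@H]2C | intermediate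
24 | methyl (5S,6S,8S)-6-acetoxy-8-[(2S)-4-(9-borabicyclo[3.3.1]nonan-9-yl)butan-2-yl]-4-methoxy-5-methyl-5,6,7,8-tetrahydronaphthalene-2-carboxylate | COC(=O)c1cc(OC)c2c(c1)[C@H]([C@@H](C)CCB3C4CCCC3CCC4)C[C@H](OC(C)=O)[C@H]2C | intermediate
25 | methyl (5S,6S,8S)-6-acetoxy-4-methoxy-5-methyl-8-[(2S)-6-methylhept-5-en-2-yl]-5,6,7,8-tetrahydronaphthalene-2-carboxylate | COC(=O)c1cc(OC)c2c(c1)[C@H]([C@@H](C)CCC=C(C)C)C[C@H](OC(C)=O)[C@H]2C | intermediate
26 | (1S,2S,4S)-6-(hydroxymethyl)-8-methoxy-1-methyl-4-[(2S)-6-methylhept-5-en-2-yl]-1,2,3,4-tetrahydronaphthalen-2-ol | OCc1cc(OC)c2c(c1)[C@H]([C@@H](C)CCC=C(C)C)C[C@H](O)[C@H]2C | intermediate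
27 | (1S,2S,4S)-6-(hydroxymethyl)-1-methyl-4-[(2S)-6-methylhept-5-en-2-yl]-1,2,3,4-tetrahydronaphthalene-2,8-diol | OCc1cc(O)c2c(c1)[C@H]([C@@H](C)CCC=C(C)C)C[C@H](O)[C@H]2C | intermediate
28 | [(5S,6S,8S)-4,6-diacetoxy-5-methyl-8-[(2S)-6-methylhept-5-en-2-yl]-5,6,7,8-tetrahydronaphthalen-2-yl]methyl acetate | CC(=O)OCc1cc(OC(C)=O)c2c(c1)[C@H]([C@@H](C)CCC=C(C)C)C[C@H](OC(C)=O)[C@H]2C | intermediate
29 | [(5S,6S,8S)-6-acetoxy-4-hydroxy-5-methyl-8-[(2S)-6-methylhept-5-en-2-yl]-5,6,7,8-tetrahydronaphthalen-2-yl]methyl acetate (CNP0210401.1) | CC(=O)OCc1cc(O)c2c(c1)[C@H]([C@@H](C)CCC=C(C)C)C[C@H](OC(C)=O)[C@H]2C | target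

**Step count:** 23 steps in total. **Longest linear sequence:** 23 steps (fully linear from methyl vanillate).

**Three steps most likely to fail, with fallbacks**

Step 6 (nitro to acid). The hindered benzylic nitromethyl group may react slowly, and the silyl ether sits in acetic acid for hours. The fallback sets out from 8 and comes back at 9. Compound 8 is deprotonated with KOt-Bu (1.0 equiv, THF, 0 °C) to the potassium nitronate of 8 F1. Ozonolysis of this nitronate (O3, CH2Cl2/MeOH, −78 °C, then Me2S) gives the aldehyde methyl 3-[(2S,3R)-4-(tert-butyldimethylsilyloxy)-3-methyl-1-oxobutan-2-yl]-5-methoxy-4-(trifluoromethylsulfonyloxy)benzoate F2. This aldehyde is oxidised without purification by Pinnick oxidation (NaClO2, NaH2PO4, 2-methylbut-2-ene, t-BuOH/H2O, 0 °C) to 9.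

Step 13 (Heck ring closure). The exocyclic allylic alcohol can be isomerised by palladium hydride to the endocyclic enol and hence to a ketone, which would erase C2. The fallback sets out from 16 and comes back at 18, bypassing 17, and closes the ring by a coupling that has no β-hydride step. Hydrostannation of the terminal alkyne with Bu3SnH catalysed by Mo(CO)3(CN-t-Bu)3 (THF, 55 °C) gives regioselectively the internal vinylstannane methyl 3-[(2R,3S,5S)-1-(tert-butyldimethylsilyloxy)-5-hydroxy-2-methyl-6-(tributylstannyl)hept-6-en-3-yl]-5-methoxy-4-(trifluoromethylsulfonyloxy)benzoate F3. Intramolecular Stille coupling of the stannane with the aryl triflate (Pd(PPh3)4, CuCl, LiCl, DMSO, 60 °C) then gives 18 directly.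

Step 14 (directed hydrogenation). The peri methoxy group twists the exocyclic alkene, and poor facial selectivity or alkene migration would spoil C1. The fallback sets out from 18 and comes back at 19, and sets C1 by SN2 methylation with inversion instead of hydrogen delivery.
- Ozonolysis of 18 (O3, CH2Cl2/MeOH, −78 °C, then Me2S) gives the ketol methyl (6S,8S)-8-[(2R)-1-(tert-butyldimethylsilyloxy)propan-2-yl]-6-hydroxy-4-methoxy-5-oxo-5,6,7,8-tetrahydronaphthalene-2-carboxylate F4.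
- LiBH(s-Bu)3 (THF, −78 °C) attacks the ketone anti to the C2 oxygen and the C4 substituent and gives the cis-diol methyl (5R,6S,8S)-8-[(2R)-1-(tert-butyldimethylsilyloxy)propan-2-yl]-5,6-dihydroxy-4-methoxy-5,6,7,8-tetrahydronaphthalene-2-carboxylate F5.
- 1,1'-Sulfonyldiimidazole and NaH (THF, 0 °C) convert the diol into the 5,6-cyclic sulfate of F5 F6.
- Me2CuLi (Et2O/THF, −40 °C) opens the sulfate at the benzylic carbon with inversion to the lithium (5S,6S,8S)-6-sulfate monoester F7, which is hydrolysed in the same flask (cat. H2SO4, 1 equiv H2O, THF) to 19.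

Further compounds
F1 | step 6 | potassium nitronate of 8 (potassium salt of the aci-nitro form) | COC(=O)c1cc(OC)c(OS(=O)(=O)C(F)(F)F)c(c1)[C@H]([C@@H](C)CO[Si](C)(C)C(C)(C)C)C=[N+]([O-])[O-].[K+]
F2 | step 6 | methyl 3-[(2S,3R)-4-(tert-butyldimethylsilyloxy)-3-methyl-1-oxobutan-2-yl]-5-methoxy-4-(trifluoromethylsulfonyloxy)benzoate | COC(=O)c1cc(OC)c(OS(=O)(=O)C(F)(F)F)c(c1)[C@H]([C@@H](C)CO[Si](C)(C)C(C)(C)C)C=O
F3 | step 13 | methyl 3-[(2R,3S,5S)-1-(tert-butyldimethylsilyloxy)-5-hydroxy-2-methyl-6-(tributylstannyl)hept-6-en-3-yl]-5-methoxy-4-(trifluoromethylsulfonyloxy)benzoate | COC(=O)c1cc(OC)c(OS(=O)(=O)C(F)(F)F)c(c1)[C@H]([C@@H](C)CO[Si](C)(C)C(C)(C)C)C[C@H](O)C(=C)[Sn](CCCC)(CCCC)CCCC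
F4 | step 14 | methyl (6S,8S)-8-[(2R)-1-(tert-butyldimethylsilyloxy)propan-2-yl]-6-hydroxy-4-methoxy-5-oxo-5,6,7,8-tetrahydronaphthalene-2-carboxylate | COC(=O)c1cc(OC)c2c(c1)[C@H]([C@@H](C)CO[Si](C)(C)C(C)(C)C)C[C@H](O)C2=O
F5 | step 14 | methyl (5R,6S,8S)-8-[(2R)-1-(tert-butyldimethylsilyloxy)propan-2-yl]-5,6-dihydroxy-4-methoxy-5,6,7,8-tetrahydronaphthalene-2-carboxylate | COC(=O)c1cc(OC)c2c(c1)[C@H]([C@@H](C)CO[Si](C)(C)C(C)(C)C)C[C@H](O)[C@@H]2O
F6 | step 14 | 5,6-cyclic sulfate of F5 | COC(=O)c1cc(OC)c2c(c1)[C@H]([C@@H](C)CO[Si](C)(C)C(C)(C)C)C[C@@H]3OS(=O)(=O)O[C@H]23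
F7 | step 14 | lithium (5S,6S,8S)-8-[(2R)-1-(tert-butyldimethylsilyloxy)propan-2-yl]-4-methoxy-2-(methoxycarbonyl)-5-methyl-5,6,7,8-tetrahydronaphthalen-6-yl sulfate | COC(=O)c1cc(OC)c2c(c1)[C@H]([C@@H](C)CO[Si](C)(C)C(C)(C)C)C[C@H](OS(=O)(=O)[O-])[C@H]2C.[Li+]
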